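## Analysis of the target

Compound 15 is an isoflavone, a 3-arylchromen-4-one. Ring A is a benzo ring with hydroxyls at C5 and C7 and 3-methylbut-2-enyl (prenyl) groups at C6 and C8, so it has no free position. Ring C is the 4-pyranone with an unsubstituted C2–H, and ring B is a 4-hydroxy-2-methoxyphenyl group joined through C1' to C3. There is no stereocentre and both prenyl alkenes are trisubstituted, so the problems are regiochemistry and chemoselectivity only. The sensitive groups are the two prenyl double bonds, each ortho to a phenol: acid converts such pairs into 2,2-dimethylchromans, and oxidants and hydrogenation are excluded. The pyranone C2 is also sensitive, since it adds hard nucleophiles with ring opening, and three phenols must be told apart from one methyl ether. The difficulty lies in placing two prenyl groups on carbon of a phloroglucinol nucleus, and in forming the C3–C1' bond to an oxygenated, ortho-substituted aryl ring under conditions the prenyl groups survive. The strategy rests on the fact that C4 and C3 are the carbonyl and methyl carbons of an ortho-hydroxyacetophenone: after one-carbon extension to an enaminone, C3 is a nucleophilic α-carbon, C2 carries an amine leaving group, and the chelated phenol oxygen (the future O1) is placed to close ring C once ring B has been delivered to C3 as an aryl cation equivalent.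

## Retrosynthetic reasoning

Target 15 is first traced back to its protected forms: phenol 14, with the two ring A hydroxyls as methoxymethyl ethers, and pivalate 13, in which the ring B hydroxyl is also esterified. No skeletal bond is cut. The two kinds of protecting group are chosen for what the earlier steps demand. The acetals on ring A leave exactly one free, chelated hydroxyl. The ester on ring B withstands the acidic, oxidising preparation of the arylating agent and makes the ring B aryl group poorer in electrons. In the forward direction the ester must be removed without opening the pyranone, and the acetals without cyclising a phenol onto a prenyl group.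

Chromone 13 is cut at C3–C1' and at O1–C2, which leads to enaminone 5 and the unsymmetrical diaryliodonium tosylate 11. The cut is made here because C3 of 5 is the most nucleophilic carbon of the molecule and needs no halogen or metal. Ring A has no free C–H that could compete. The same operation closes ring C, because the dimethylamino group on C2 is a leaving group for the neighbouring phenol. The forward reaction must transfer the 2-methoxy-4-(pivaloyloxy)phenyl group and not the trimethoxyphenyl group, and it must arylate carbon and not oxygen.

Enaminone 5 is cut at the C2=C3 double bond. C2 comes from a one-carbon amide acetal reagent condensed onto the acetyl methyl group of ketone 4. Ketone 4 in turn is the bis-acetal of triol 3. These are functional-group steps on a symmetrical substrate; the forward acetalisation only has to stop after two of the three hydroxyls.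

Triol 3 is cut at the two aryl–CH2 bonds, giving 2,4,6-trihydroxyacetophenone 1 and two equivalents of prenyl bromide 2. The acetyl group of 1 already contains C4 and C3, and C3 and C5 of 1 are the only free ring carbons and are equivalent. Double C-alkylation can therefore give only one diprenyl constitution.

Iodonium salt 11 is cut at the bond between iodine and the trimethoxyphenyl ring. This gives aryl iodide 8, oxidised in the flask to the trivalent iodine species 10, and 1,3,5-trimethoxybenzene 9, whose three C–H positions are equivalent. Iodide 8 is traced by halogen exchange to bromide 7 and by acylation to 4-bromo-3-methoxyphenol 6. The position of the halogen in 6 marks C1' from the start, so no electrophilic halogenation with a regiochemical question is needed.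

## Alternatives that were turned down

Alternative 1: Ring C is cut at C3–C4. The precursor is keto aldehyde A2, a ring A salicylaldehyde whose phenol oxygen carries the ring B phenacyl group. A carbene from an N-mesityl bicyclic triazolium salt and an amidine base turns the aldehyde into an acyl anion equivalent. This adds to the tethered aryl ketone and gives the racemic 3-hydroxychroman-4-one A1, which must then be dehydrated across C2–C3.
- For it: the closure is organocatalytic and metal-free, and only the aldehyde can act as acyl donor, so the crossed benzoin is chemoselective by design. Ring B enters as a simple phenacyl electrophile, with no hypervalent iodine reagent to prepare; on that point it is at least as strong as the chosen route.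
- Against it: the aldehyde of A2 lies between two ortho oxygens and is deactivated by three oxygen donors, so carbene addition is slow. The same base can enolise the α-aryloxy ketone and start the aldol-type benzofuran closure (Rap–Stoermer pathway) on the same aldehyde.
- Against it: A1 contains a quaternary stereocentre that is made only to be destroyed. Its hydroxyl is α, not β, to the carbonyl, so dehydration is not an E1cB process and needs activation or ionisation under conditions that threaten the prenyl groups and the acetals.
- Against it: the formyl group of A2 needs a separate formylation of the diprenylated ring A nucleus, whereas C4 is already present in 1.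
- In its place the chosen route reaches the chromone oxidation level directly, uses no base in the ring-forming step, and creates no stereocentre.

Alternative 2: Ring A is cut at C4a–C5. Rings C and B are assembled first as a 3-aryl-4-pyranone that carries, at the future C8a, a β-keto tert-butyl ester chain with both prenyl groups on its α-carbons (A4, a mixture of diastereomers). Heating in an aromatic solvent thermolyses the tert-butyl ester to acylketene A5. Its dienol forms a 1,3,5-triene with the pyranone double bond, and 6π-electrocyclisation onto the pyranone C–H carbon followed by tautomerisation gives the 5,7-dihydroxy arene A3, which needs only desilylation.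
- For it, and stronger than the chosen route on three points: both prenyl groups are fixed on sp3 carbons before ring A exists, the ring A phenols never need protection, and the end-game is a fluoride desilylation and not an acid treatment of prenylphenols.
- Against it: A4 is a doubly α-substituted polycarbonyl chain on a pyranone. It must be built by a long linear series of enolate acylations and alkylations on intermediates prone to retro-Claisen cleavage, decarboxylation and O-alkylation.
- Against it: the electrocyclisation needs enolisation towards C8 in the right geometry and interrupts the pyranone conjugation, and A5 is trapped by any stray nucleophile.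
- In exchange for less control in the prenylation, the chosen route is far shorter and convergent from commercial aromatics, and its one uncertain C–C bond formation has precedent on its substrate class.

Alternative 3: Both bonds to C4 are cut (C4a–C4 and C4–C3). The ring A iodide A7 and the α-aryl-β-methoxyvinyl boronate A8 are joined by a carbonylative Suzuki–Miyaura coupling (PdCl2(dppf), K2CO3), which inserts a one-carbon carbonyl unit between them and gives the β-methoxy enone A6. Acid would then remove all four acetals, and one of the two equivalent ortho phenols would displace methoxide to close ring C.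
- For it: it is highly convergent, and the symmetrical tris-acetal of ring A avoids having to stop protection after two hydroxyls. One acidic operation performs every deprotection and the ring closure, one operation fewer than the chosen end-game; there it is stronger.
- Against it: the iodine of A7 is flanked by two alkoxy groups buttressed by prenyl groups on a very electron-rich ring, so oxidative addition to zerovalent palladium is slow and the aroylpalladium intermediate is crowded.
- Against it: A8 is a 1,1-disubstituted alkenyl boronate whose boron sits on the nucleophilic carbon of an enol ether. It transmetallates slowly and protodeboronates readily, and direct coupling without carbonyl insertion is a further leak.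
- Against it: A7 needs double C-prenylation of the ring A nucleus without the moderating acyl group, followed by iodination in the presence of two alkenes. A8 needs its own multi-step synthesis with defined geometry.
- In the chosen route C4 is present from the first compound, the C3–aryl bond forms without metal at the most nucleophilic carbon, and no cross-coupling at a doubly ortho-substituted centre is required.

Key step: step 7

Assumption (remark on the chemistry): 4-bromo-3-methoxyphenol is taken as the commercial source of ring B because its halogen already marks C1'.

## Route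

Step 1
Reactants: 1 2,4,6-trihydroxyacetophenone; 2 prenyl bromide (1-bromo-3-methylbut-2-ene)
Product: 3 1-[2,4,6-trihydroxy-3,5-bis(3-methylbut-2-enyl)phenyl]ethanone
Conditions: 2 (2.2 equiv. in all), 10% aq. KOH, 0 °C to rt
Reagents that add atoms: prenyl bromide (second equivalent of 2), CC(C)=CCBr
Why: C-alkylation of an ambident phloroglucinol phenolate (aromatic C-prenylation), with water solvating the oxygens so that the soft allylic bromide is steered to carbon. The first equivalent of 2 alkylates one of the two equivalent free ring carbons and the second equivalent, entered above as the atom-adding reagent, takes the only one left, so the symmetrical diprenyl ketone should result. It is to be separated from mono- and over-alkylated material.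

Step 2
Reactants: 3 1-[2,4,6-trihydroxy-3,5-bis(3-methylbut-2-enyl)phenyl]ethanone
Product: 4 1-[2-hydroxy-4,6-bis(methoxymethoxy)-3,5-bis(3-methylbut-2-enyl)phenyl]ethanone
Conditions: MOMCl (2.2 equiv.), i-Pr2NEt, CH2Cl2, 0 °C to rt
Reagents that add atoms: chloromethyl methyl ether, COCCl
Why: O-alkylation of phenols to mixed acetals. The para hydroxyl and one of the two equivalent ortho hydroxyls react, after which the last hydroxyl is hydrogen-bonded to the acetyl oxygen and much less nucleophilic, so the reaction should stop at the bis-ether.

Step 3
Reactants: 4 1-[2-hydroxy-4,6-bis(methoxymethoxy)-3,5-bis(3-methylbut-2-enyl)phenyl]ethanone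
Product: 5 (E)-3-(dimethylamino)-1-[2-hydroxy-4,6-bis(methoxymethoxy)-3,5-bis(3-methylbut-2-enyl)phenyl]prop-2-en-1-one
Conditions: Me2NCH(OMe)2 (3 equiv.), PhMe, 95 °C
Reagents that add atoms: N,N-dimethylformamide dimethyl acetal, COC(OC)N(C)C
Why: Enaminone formation by condensation of the methyl ketone with an amide acetal: the ketone enolate adds to the formamidinium ion and methanol is lost. The (E) geometry is the thermodynamic one and has no bearing on later steps.

Step 4
Reactants: 6 4-bromo-3-methoxyphenol
Product: 7 4-bromo-3-methoxyphenyl pivalate
Conditions: PivCl, Et3N, DMAP (cat.), CH2Cl2, 0 °C to rt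
Reagents that add atoms: pivaloyl chloride, CC(C)(C)C(=O)Cl
Why: Acylation of a phenol under nucleophilic catalysis. The hindered ester is chosen to survive the acidic oxidation of step 6 and the amine released in step 7.

Step 5
Reactants: 7 4-bromo-3-methoxyphenyl pivalate
Product: 8 4-iodo-3-methoxyphenyl pivalate
Conditions: NaI (2 equiv.), CuI (5 mol %), trans-N,N'-dimethylcyclohexane-1,2-diamine (10 mol %), 1,4-dioxane, 110 °C
Reagents that add atoms: sodium iodide, [Na+].[I-]
Why: Copper-catalysed aromatic Finkelstein halogen exchange, driven by precipitation of NaBr from dioxane. The halogen position is inherited from 6, and a hindered aryl ester should tolerate the neutral conditions.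

Step 6
Reactants: 8 4-iodo-3-methoxyphenyl pivalate; 9 1,3,5-trimethoxybenzene
Product: 11 [2-methoxy-4-(pivaloyloxy)phenyl](2,4,6-trimethoxyphenyl)iodonium tosylate, via aryl hydroxy(tosyloxy)iodane 10 (not isolated)
Conditions: mCPBA (1.1 equiv.), TsOH·H2O (1.0 equiv.), MeCN, 50 °C; then 9 (1.0 equiv.), rt; trituration with Et2O
Reagents that add atoms: p-toluenesulfonic acid monohydrate, Cc1ccc(S(=O)(=O)O)cc1.O
Why: One-pot diaryliodonium synthesis. The peracid oxidises the aryl iodide to the Koser-type trivalent iodine species 10, which substitutes the very electron-rich arene 9 by electrophilic aromatic substitution at one of its three equivalent positions, and the salt should precipitate.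

Step 7
Reactants: 5 (E)-3-(dimethylamino)-1-[2-hydroxy-4,6-bis(methoxymethoxy)-3,5-bis(3-methylbut-2-enyl)phenyl]prop-2-en-1-one; 11 [2-methoxy-4-(pivaloyloxy)phenyl](2,4,6-trimethoxyphenyl)iodonium tosylate
Product: 13 5,7-bis(methoxymethoxy)-3-[2-methoxy-4-(pivaloyloxy)phenyl]-6,8-bis(3-methylbut-2-enyl)chromen-4-one, via 2-(dimethylamino)chroman-4-one aminal 12 (not isolated)
Conditions: 11 (1.2 equiv.), DMF, 80 °C, no base, N2
Reagents that add atoms: none
Why: The polarised enaminone attacks the trivalent iodine centre of 11 through its α-carbon (the future C3) with displacement of tosylate, and reductive ligand coupling in the resulting λ3-iodane joins C3 to the ipso carbon of the 2-methoxy-4-(pivaloyloxy)phenyl group while 2-iodo-1,3,5-trimethoxybenzene departs. The α-aryl iminium ion so formed is trapped by the neighbouring phenol in a 6-exo-trig closure (O1–C2) to aminal 12, and β-elimination of dimethylamine towards the C4 carbonyl then gives the chromone. The two transient stereocentres of 12 are erased in that elimination, so the product has no stereocentre and nothing needs to be controlled. The closest known reaction type is the metal-free tandem α-C–H arylation and annulation of ortho-hydroxyaryl enaminones with diaryliodonium salts to 3-arylchromones. Transfer of the correct aryl group relies on the trimethoxyphenyl ligand, which is the most electron-rich arene on iodine, accepts the nucleophile least readily at its ipso carbon, and therefore stays on iodine. C-arylation over O-arylation relies on the absence of base, so that the phenol remains protonated and hydrogen-bonded to the carbonyl. Reaction at the enaminone and not at the prenyl alkenes follows from the much higher nucleophilicity of the push–pull alkene and from the absence of any free C–H on ring A. The acid set free is buffered as dimethylammonium tosylate, which the acetals and the pivalate should tolerate.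

Step 8
Reactants: 13 5,7-bis(methoxymethoxy)-3-[2-methoxy-4-(pivaloyloxy)phenyl]-6,8-bis(3-methylbut-2-enyl)chromen-4-one
Product: 14 3-(4-hydroxy-2-methoxyphenyl)-5,7-bis(methoxymethoxy)-6,8-bis(3-methylbut-2-enyl)chromen-4-one
Conditions: K2CO3 (2 equiv.), MeOH/THF, 0 °C to rt
Reagents that add atoms: none
Why: Base-mediated methanolysis (transesterification) of an aryl ester, which is far more reactive than the acetals. The mild carbonate base at or below room temperature should leave the pyranone ring closed.

Step 9
Reactants: 14 3-(4-hydroxy-2-methoxyphenyl)-5,7-bis(methoxymethoxy)-6,8-bis(3-methylbut-2-enyl)chromen-4-one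
Product: 15 5,7-dihydroxy-3-(4-hydroxy-2-methoxyphenyl)-6,8-bis(3-methylbut-2-enyl)chromen-4-one
Conditions: 3 M aq. HCl, MeOH, 45 °C
Reagents that add atoms: none
Why: Acid-catalysed acetal exchange with methanol removes both methoxymethyl groups as dimethoxymethane. The acetal oxygens are protonated much more readily than the trisubstituted alkenes, so short exposure to dilute acid should free the phenols before chroman formation sets in.

## Compound list

1 | 2,4,6-trihydroxyacetophenone | CC(=O)c1c(O)cc(O)cc1O | starting material
2 | prenyl bromide (1-bromo-3-methylbut-2-ene) | CC(C)=CCBr | starting material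
3 | 1-[2,4,6-trihydroxy-3,5-bis(3-methylbut-2-enyl)phenyl]ethanone | CC(=O)c1c(O)c(CC=C(C)C)c(O)c(CC=C(C)C)c1O | intermediate
4 | 1-[2-hydroxy-4,6-bis(methoxymethoxy)-3,5-bis(3-methylbut-2-enyl)phenyl]ethanone | CC(=O)c1c(O)c(CC=C(C)C)c(OCOC)c(CC=C(C)C)c1OCOC | intermediate
5 | (E)-3-(dimethylamino)-1-[2-hydroxy-4,6-bis(methoxymethoxy)-3,5-bis(3-methylbut-2-enyl)phenyl]prop-2-en-1-one | CN(C)/C=C/C(=O)c1c(O)c(CC=C(C)C)c(OCOC)c(CC=C(C)C)c1OCOC | intermediate
6 | 4-bromo-3-methoxyphenol | COc1cc(O)ccc1Br | starting material
7 | 4-bromo-3-methoxyphenyl pivalate | COc1cc(OC(=O)C(C)(C)C)ccc1Br | intermediate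
8 | 4-iodo-3-methoxyphenyl pivalate | COc1cc(OC(=O)C(C)(C)C)ccc1I | intermediate
9 | 1,3,5-trimethoxybenzene | COc1cc(OC)cc(OC)c1 | starting material
10 | 4-[hydroxy(tosyloxy)-λ3-iodanyl]-3-methoxyphenyl pivalate | COc1cc(OC(=O)C(C)(C)C)ccc1I(O)OS(=O)(=O)c1ccc(C)cc1 | intermediate (not isolated)
11 | [2-methoxy-4-(pivaloyloxy)phenyl](2,4,6-trimethoxyphenyl)iodonium tosylate | COc1cc(OC(=O)C(C)(C)C)ccc1[I+]c1c(OC)cc(OC)cc1OC.Cc1ccc(S(=O)(=O)[O-])cc1 | intermediate
12 | 2-(dimethylamino)-5,7-bis(methoxymethoxy)-3-[2-methoxy-4-(pivaloyloxy)phenyl]-6,8-bis(3-methylbut-2-enyl)chroman-4-one (racemic mixture of diastereomers) | COCOc1c(CC=C(C)C)c(OCOC)c2C(=O)C(c3ccc(OC(=O)C(C)(C)C)cc3OC)C(N(C)C)Oc2c1CC=C(C)C | intermediate (not isolated)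
13 | 5,7-bis(methoxymethoxy)-3-[2-methoxy-4-(pivaloyloxy)phenyl]-6,8-bis(3-methylbut-2-enyl)chromen-4-one | COCOc1c(CC=C(C)C)c(OCOC)c2c(=O)c(-c3ccc(OC(=O)C(C)(C)C)cc3OC)coc2c1CC=C(C)C | intermediate
14 | 3-(4-hydroxy-2-methoxyphenyl)-5,7-bis(methoxymethoxy)-6,8-bis(3-methylbut-2-enyl)chromen-4-one | COCOc1c(CC=C(C)C)c(OCOC)c2c(=O)c(-c3ccc(O)cc3OC)coc2c1CC=C(C)C | intermediate
15 | 5,7-dihydroxy-3-(4-hydroxy-2-methoxyphenyl)-6,8-bis(3-methylbut-2-enyl)chromen-4-one | COc1cc(O)ccc1-c1coc2c(CC=C(C)C)c(O)c(CC=C(C)C)c(O)c2c1=O | target

## Step count and least certain steps

Total step count: 9. Longest linear sequence: 6 steps (steps 1, 2, 3, 7, 8, 9, or equally steps 4, 5, 6, 7, 8, 9).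

Step 7 (key step). Two things are most likely to go wrong. The first is premature ring closure: the ammonium tosylate that accumulates can promote addition of the phenol to the enaminone and loss of the amine before C3 is arylated, which removes the nucleophilic carbon. The second is slow or unselective ligand coupling: the aryl group to be transferred is itself oxygenated and ortho-substituted, so the electronic gap to the trimethoxyphenyl ligand is narrower than usual. The fallback uses a different bond-forming logic and sets out from 5 and 7. Treatment of 5 with I2 and pyridine in CHCl3 at rt should iodinate the α-carbon and close the ring to 3-iodo-5,7-bis(methoxymethoxy)-6,8-bis(3-methylbut-2-enyl)chromen-4-one F1. In parallel, 7 would be borylated (B2pin2, PdCl2(dppf), KOAc, 1,4-dioxane, 90 °C) to 3-methoxy-4-(4,4,5,5-tetramethyl-1,3,2-dioxaborolan-2-yl)phenyl pivalate F2. Suzuki–Miyaura coupling of F1 with F2 (Pd(PPh3)4, aq. Na2CO3, DME, 80 °C) should come back to the route at 13. Partial loss of the pivalate under the aqueous base would only give 14, the next compound.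

Step 1. The likely failure is poor control of the degree and site of alkylation: stopping at the mono-prenyl stage, O-prenylation, or a third alkylation on an already substituted carbon with dearomatisation. This would leave a mixture from which 3 is recovered with difficulty. The fallback sets out from 1 and returns at 3. Allyl bromide (2.1 equiv.) and K2CO3 in acetone should give 1-[2,4-bis(allyloxy)-6-hydroxyphenyl]ethanone F3. Heating F3 in N,N-diethylaniline at about 195 °C should bring about a double aromatic Claisen rearrangement to 1-[3,5-diallyl-2,4,6-trihydroxyphenyl]ethanone F4. The C2 ether can reach only C3, or C5 by Cope relay if C3 is occupied, and the C4 ether takes the remaining position, so all sequences converge. Cross-metathesis of F4 with excess 2-methylbut-2-ene (second-generation Grubbs catalyst, CH2Cl2, 40 °C) should convert both allyl groups into prenyl groups and give 3.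

Step 6. The likely failure is self-condensation of the electron-rich trivalent iodine intermediate with unreacted aryl iodide, or over-oxidation at elevated temperature. Slow acid-mediated loss of the pivalate in the presence of the sulfonic acid hydrate is a further risk. The fallback separates oxidation from arylation and avoids strong acid; it sets out from 8 and returns at 11. NaBO3·4H2O in AcOH at 45 °C should give isolable 4-(diacetoxy-λ3-iodanyl)-3-methoxyphenyl pivalate F5. F5 and 9 in 2,2,2-trifluoroethanol at rt should condense to [2-methoxy-4-(pivaloyloxy)phenyl](2,4,6-trimethoxyphenyl)iodonium acetate F6. Addition of TsOH·H2O (1 equiv.) to F6 should exchange acetate for tosylate and give 11.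

Step 9. The likely failure is acid-promoted addition of a freshly liberated C5 or C7 hydroxyl to the adjacent prenyl double bond (cycloetherification), competing with slow cleavage of the hindered C7 acetal. The fallback replaces acid-labile protection by allyl ethers that are removed under neutral to basic conditions; it sets out from 3 and returns at 15. Allyl bromide (2.2 equiv.) and K2CO3 in acetone should give 1-[4,6-bis(allyloxy)-2-hydroxy-3,5-bis(3-methylbut-2-enyl)phenyl]ethanone F7. Condensation as in step 3 should give (E)-1-[4,6-bis(allyloxy)-2-hydroxy-3,5-bis(3-methylbut-2-enyl)phenyl]-3-(dimethylamino)prop-2-en-1-one F8. Arylation and annulation of F8 with 11 as in step 7 should give 5,7-bis(allyloxy)-3-[2-methoxy-4-(pivaloyloxy)phenyl]-6,8-bis(3-methylbut-2-enyl)chromen-4-one F9. Pd(PPh3)4 (cat.) with K2CO3 in MeOH at 40 °C should cleave both aryl allyl ethers of F9 through π-allyl complexes of palladium and methanolyse the pivalate in the same flask, giving 15.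

## Further compounds

F1 | step 7 | 3-iodo-5,7-bis(methoxymethoxy)-6,8-bis(3-methylbut-2-enyl)chromen-4-one | COCOc1c(CC=C(C)C)c(OCOC)c2c(=O)c(I)coc2c1CC=C(C)C
F2 | step 7 | 3-methoxy-4-(4,4,5,5-tetramethyl-1,3,2-dioxaborolan-2-yl)phenyl pivalate | COc1cc(OC(=O)C(C)(C)C)ccc1B1OC(C)(C)C(C)(C)O1
F3 | step 1 | 1-[2,4-bis(allyloxy)-6-hydroxyphenyl]ethanone | CC(=O)c1c(O)cc(OCC=C)cc1OCC=C
F4 | step 1 | 1-[3,5-diallyl-2,4,6-trihydroxyphenyl]ethanone | CC(=O)c1c(O)c(CC=C)c(O)c(CC=C)c1O
F5 | step 6 | 4-(diacetoxy-λ3-iodanyl)-3-methoxyphenyl pivalate | COc1cc(OC(=O)C(C)(C)C)ccc1I(OC(C)=O)OC(C)=O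
F6 | step 6 | [2-methoxy-4-(pivaloyloxy)phenyl](2,4,6-trimethoxyphenyl)iodonium acetate | COc1cc(OC(=O)C(C)(C)C)ccc1[I+]c1c(OC)cc(OC)cc1OC.CC(=O)[O-]
F7 | step 9 | 1-[4,6-bis(allyloxy)-2-hydroxy-3,5-bis(3-methylbut-2-enyl)phenyl]ethanone | CC(=O)c1c(O)c(CC=C(C)C)c(OCC=C)c(CC=C(C)C)c1OCC=C
F8 | step 9 | (E)-1-[4,6-bis(allyloxy)-2-hydroxy-3,5-bis(3-methylbut-2-enyl)phenyl]-3-(dimethylamino)prop-2-en-1-one | CN(C)/C=C/C(=O)c1c(O)c(CC=C(C)C)c(OCC=C)c(CC=C(C)C)c1OCC=C
F9 | step 9 | 5,7-bis(allyloxy)-3-[2-methoxy-4-(pivaloyloxy)phenyl]-6,8-bis(3-methylbut-2-enyl)chromen-4-one | C=CCOc1c(CC=C(C)C)c(OCC=C)c2c(=O)c(-c3ccc(OC(=O)C(C)(C)C)cc3OC)coc2c1CC=C(C)C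
A1 | alternative 1 | racemic 3-hydroxy-3-[2-methoxy-4-(methoxymethoxy)phenyl]-5,7-bis(methoxymethoxy)-6,8-bis(3-methylbut-2-enyl)chroman-4-one | O=C1c2c(OCOC)c(CC=C(C)C)c(OCOC)c(CC=C(C)C)c2OCC1(O)c1ccc(OCOC)cc1OC
A2 | alternative 1 | 2-{2-[2-methoxy-4-(methoxymethoxy)phenyl]-2-oxoethoxy}-4,6-bis(methoxymethoxy)-3,5-bis(3-methylbut-2-enyl)benzaldehyde | O=Cc1c(OCOC)c(CC=C(C)C)c(OCOC)c(CC=C(C)C)c1OCC(=O)c1ccc(OCOC)cc1OC
A3 | alternative 2 | 5,7-dihydroxy-3-[2-methoxy-4-(triisopropylsilyloxy)phenyl]-6,8-bis(3-methylbut-2-enyl)chromen-4-one | COc1cc(O[Si](C(C)C)(C(C)C)C(C)C)ccc1-c1coc2c(CC=C(C)C)c(O)c(CC=C(C)C)c(O)c2c1=O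
A4 | alternative 2 | tert-butyl 4-{5-[2-methoxy-4-(triisopropylsilyloxy)phenyl]-4-oxo-4H-pyran-2-yl}-7-methyl-2-(3-methylbut-2-enyl)-3-oxooct-6-enoate (mixture of diastereomers) | CC(C)=CCC(C(=O)OC(C)(C)C)C(=O)C(CC=C(C)C)c1cc(=O)c(-c2ccc(O[Si](C(C)C)(C(C)C)C(C)C)cc2OC)co1
A5 | alternative 2 | 4-{5-[2-methoxy-4-(triisopropylsilyloxy)phenyl]-4-oxo-4H-pyran-2-yl}-7-methyl-2-(3-methylbut-2-enyl)octa-1,6-diene-1,3-dione (acylketene) | CC(C)=CCC(=C=O)C(=O)C(CC=C(C)C)c1cc(=O)c(-c2ccc(O[Si](C(C)C)(C(C)C)C(C)C)cc2OC)co1
A6 | alternative 3 | (E)-3-methoxy-2-[2-methoxy-4-(methoxymethoxy)phenyl]-1-[2,4,6-tris(methoxymethoxy)-3,5-bis(3-methylbut-2-enyl)phenyl]prop-2-en-1-one | CO/C=C(\c1ccc(OCOC)cc1OC)C(=O)c1c(OCOC)c(CC=C(C)C)c(OCOC)c(CC=C(C)C)c1OCOC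
A7 | alternative 3 | 2-iodo-1,3,5-tris(methoxymethoxy)-4,6-bis(3-methylbut-2-enyl)benzene | COCOc1c(I)c(OCOC)c(CC=C(C)C)c(OCOC)c1CC=C(C)C
A8 | alternative 3 | 2-{(Z)-2-methoxy-1-[2-methoxy-4-(methoxymethoxy)phenyl]ethenyl}-4,4,5,5-tetramethyl-1,3,2-dioxaborolane | CO/C=C(\c1ccc(OCOC)cc1OC)B1OC(C)(C)C(C)(C)O1
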